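**Plan**

1. Retrosynthetic cuts: first the C3–O ester bond (back to a C3–C4 epoxide plus the acid), then the C5–O acyl bond, the epoxide oxygen, the C2–O bond of an oxygen bridge, and last C1–C2 and C5–C6 of the ring.
2. Enabling feature: ring atoms C2–C3–C4–C5, with oxygen on C5 and an sp2 C2 beside the ester-bearing C1, are a furan whose C2–O–C5 bridge was opened by β-elimination; C1, C6 and the carboxyl carbon are an acrylate.
3. Forward: the cyclohexene is the only ring built and arises in step 1 as a 7-oxanorbornene from furan and an acrylimide. Methanolysis, bridge opening, C5 acylation, C3–C4 epoxidation and palladium-catalysed addition of the acid at C3 follow, without protecting groups.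
4. Stereochemistry: C5 is the oxygen-bearing bridgehead set by the copper–bis(oxazoline) catalyst. C4 and C3 are relayed from it: epoxidation anti to the C5 ester, then double inversion at C3 on palladium, which leaves the C3 ester cis to the C4 hydroxyl.

Key step: step 1

Assumption: the Cu(SbF6)2 complex of the (4R,4'R) ligand is taken to give the (2R) endo adduct, the mirror image of the established outcome with the (4S,4'S) ligand. Atom numbers C1 to C6 are those of the target ring (C1 bears CO2Me).

**Route**

Step 1
Reactants: 1 furan; 2 3-acryloyl-1,3-oxazolidin-2-one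
Product: 3 3-[(1R,2R,4R)-7-oxabicyclo[2.2.1]hept-5-ene-2-carbonyl]-1,3-oxazolidin-2-one (endo adduct; the bridgehead next to the CH2 is the future C5)
Conditions: CuCl2 (5 mol%), AgSbF6 (10 mol%), 2,2'-isopropylidenebis[(4R)-4-tert-butyl-2-oxazoline] (5.5 mol%), CH2Cl2, rt, filter; then 2, furan (10 equiv), −78 °C, 48 h; cold filtration through silica; chromatography and recrystallisation to remove the exo isomer
Reagents that add atoms: none
Why: The imide binds the square-planar divalent copper centre of the ligand–Cu(SbF6)2 complex through both carbonyl groups in its s-cis form, and furan adds to the activated alkene in a concerted suprafacial [4+2] cycloaddition; the closest known reaction type is the bis(oxazoline)–copper-catalysed Diels–Alder reaction of acryloyl oxazolidinones with cyclopentadiene and furan. The six-membered carbocycle closes by intermolecular cycloaddition in which C1–C2 and C5–C6 form together, the furan oxygen remaining as the one-atom bridge. The configuration of the imide-bearing carbon follows from a tert-butyl group of the ligand blocking one face of the chelated acrylate, the two bridgeheads are fixed relative to each other by suprafacial addition across furan, and their sense relative to the imide carbon comes from the endo transition state favoured under kinetic control at −78 °C. The step needs both enantioface and endo selectivity, because an exo adduct formed on the same acrylate face carries mirror-image bridgeheads and would give the enantiomeric diene in step 3. Two-point chelation by the oxazolidinone carbonyl of the dienophile secures the first and low temperature the second, and purification of the crystalline endo imide should remove the remaining exo isomer. The cycloaddition is reversible, so the Lewis acid is removed cold before the mixture is warmed.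

Step 2
Reactants: 3 endo oxanorbornene imide
Product: 4 methyl (1R,2R,4R)-7-oxabicyclo[2.2.1]hept-5-ene-2-carboxylate
Conditions: NaOMe (1.1 equiv), MeOH–CH2Cl2, 0 °C, 15 min; NH4Cl (aq)
Reagents that add atoms: sodium methoxide, [Na+].[O-]C
Why: Base-mediated methanolysis (transacylation) of an N-acyl oxazolidinone, in which methoxide attacks the more electrophilic exocyclic carbonyl and expels the oxazolidinone without touching the bridgeheads; epimerisation at the α-carbon would be harmless because that carbon becomes sp2 in step 3.

Step 3
Reactants: 4 methyl oxanorbornene ester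
Product: 5 methyl (5R)-5-hydroxycyclohexa-1,3-diene-1-carboxylate
Conditions: LiN(SiMe3)2 (1.1 equiv), THF, −78 °C; NH4Cl (aq), cold work-up, used promptly
Reagents that add atoms: none
Why: E1cB β-elimination, in which the ester enolate expels the bridging oxygen from the adjacent bridgehead with release of ring strain to give the conjugated diene ester, while the other bridgehead keeps its C–O bond and becomes the (5R) carbinol; low temperature and a mild quench should avoid dehydration to methyl benzoate.

Step 4
Reactants: 5 hydroxy diene; 6 (2E)-3-methylpent-2-enoic acid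
Product: 7 methyl (5R)-5-{[(2E)-3-methylpent-2-enoyl]oxy}cyclohexa-1,3-diene-1-carboxylate
Conditions: 6 (1.2 equiv), DCC (1.2 equiv), DMAP (0.1 equiv), CH2Cl2, 0 °C
Reagents that add atoms: none
Why: Steglich esterification acylates the secondary allylic alcohol with retention because the C5–O bond is not broken, and catalytic DMAP at 0 °C should limit deconjugation of the enoate and elimination to the arene.

Step 5
Reactants: 7 C5-acyloxy diene
Product: 8 methyl (1R,5R,6S)-5-{[(2E)-3-methylpent-2-enoyl]oxy}-7-oxabicyclo[4.1.0]hept-2-ene-3-carboxylate (C3–C4 epoxide on the face opposite the C5 ester)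
Conditions: mCPBA (1.2 equiv), NaHCO3, CH2Cl2, 0 °C to rt
Reagents that add atoms: 3-chloroperoxybenzoic acid (mCPBA), OOC(=O)c1cccc(Cl)c1
Why: Prilezhaev epoxidation selects the least electron-poor alkene (C3=C4, the γ,δ bond of the dienoate) and, with no hydrogen-bond donor present, should approach the face opposite the pseudoaxial C5 acyloxy group, setting C3 and C4 by substrate control; the buffer protects the vinyl epoxide from acid opening.

Step 6
Reactants: 8 anti vinyl epoxide; 6 (2E)-3-methylpent-2-enoic acid
Product: 9 methyl (3R,4S,5R)-4-hydroxy-3,5-bis{[(2E)-3-methylpent-2-enoyl]oxy}cyclohex-1-ene-1-carboxylate (target)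
Conditions: 6 (1.5 equiv), Pd(PPh3)4 (5 mol%), THF, 0 °C to rt
Reagents that add atoms: none
Why: Tsuji–Trost-type opening of a vinyl epoxide, in which zerovalent palladium ionises the allylic C3–O bond with inversion to a π-allyl complex of divalent palladium (C1 to C3) bearing a C4 alkoxide, the acid protonates the alkoxide, and its carboxylate attacks C3 (the terminus remote from the ester) on the face away from the metal, so that double inversion places the new ester cis to the free C4 hydroxyl and keeps the enoate conjugated.

**Compound list**

1 | furan | c1ccoc1 | starting material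
2 | 3-acryloyl-1,3-oxazolidin-2-one | C=CC(=O)N1CCOC1=O | starting material
3 | 3-[(1R,2R,4R)-7-oxabicyclo[2.2.1]hept-5-ene-2-carbonyl]-1,3-oxazolidin-2-one (endo) | O=C(N1CCOC1=O)[C@@H]2C[C@@H]3C=C[C@H]2O3 | intermediate
4 | methyl (1R,2R,4R)-7-oxabicyclo[2.2.1]hept-5-ene-2-carboxylate | COC(=O)[C@@H]1C[C@@H]2C=C[C@H]1O2 | intermediate
5 | methyl (5R)-5-hydroxycyclohexa-1,3-diene-1-carboxylate | COC(=O)C1=CC=C[C@H](O)C1 | intermediate
6 | (2E)-3-methylpent-2-enoic acid | CC/C(C)=C/C(=O)O | starting material
7 | methyl (5R)-5-{[(2E)-3-methylpent-2-enoyl]oxy}cyclohexa-1,3-diene-1-carboxylate | COC(=O)C1=CC=C[C@H](OC(=O)/C=C(\C)CC)C1 | intermediate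
8 | methyl (1R,5R,6S)-5-{[(2E)-3-methylpent-2-enoyl]oxy}-7-oxabicyclo[4.1.0]hept-2-ene-3-carboxylate | O1[C@@H]2C=C(C(=O)OC)C[C@@H](OC(=O)/C=C(\C)CC)[C@H]12 | intermediate
9 | methyl (3R,4S,5R)-4-hydroxy-3,5-bis{[(2E)-3-methylpent-2-enoyl]oxy}cyclohex-1-ene-1-carboxylate | CC/C(C)=C/C(=O)O[C@@H]1C=C(C(=O)OC)C[C@@H](OC(=O)/C=C(\C)CC)[C@@H]1O | target

**Count**

Total steps: 6. Longest linear sequence: 6 steps (from 1 and 2 to 9).

**Steps most likely to fail**

Step 6. The π-allyl intermediate may lose a β-hydrogen and aromatise, the carboxylate may attack with poor regiocontrol, or repeated ionisation of the allylic ester product may erode the configuration at C3. The fallback avoids palladium and sets out from 5. Upjohn dihydroxylation (OsO4 cat., NMO, acetone–water) of C3=C4 on the face opposite the C5 hydroxyl should give methyl (3R,4S,5R)-3,4,5-trihydroxycyclohex-1-ene-1-carboxylate (methyl shikimate) F1. Two-fold Steglich acylation with 6 (2.1 equiv, DCC, catalytic DMAP, CH2Cl2, −20 °C) then relies on the C4 hydroxyl, flanked on both sides, being the least reactive. Regioisomers would be removed by chromatography and base kept to a minimum to suppress acyl migration. The sequence returns to the route at 9.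

Step 5. Facial selectivity of the epoxidation may be poor because an ester is a weaker steric director than a silyl ether, and the vinyl epoxide may open under the acidic by-product. The fallback sets out from 7. OsO4/NMO dihydroxylation, for which attack anti to an allylic oxygen is well established, should give methyl 5-O-[(2E)-3-methylpent-2-enoyl]shikimate F2. 1,1'-Carbonyldiimidazole in CH2Cl2 converts the cis diol into the 3,4-cyclic carbonate of methyl 5-O-[(2E)-3-methylpent-2-enoyl]shikimate F3. Treatment with Pd(PPh3)4 and 6 in THF ionises the allylic C3–O bond with loss of carbon dioxide, giving the same π-allyl alkoxide as from 8 and, after carboxylate attack at C3, compound 9, where the route is rejoined.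

Step 1. Cycloreversion during a long reaction or on warming with the Lewis acid present, and incomplete endo selectivity, may erode the enantiomeric purity of the bridgeheads. The fallback sets out from 1 and replaces catalysis by resolution. Uncatalysed Diels–Alder reaction of furan with acrylic acid (C=CC(=O)O; neat, hydroquinone, rt) should give crystalline racemic endo-7-oxabicyclo[2.2.1]hept-5-ene-2-carboxylic acid F4. Fractional crystallisation with 1-phenylethylamine, its enantiomer chosen so that the required acid forms the less soluble diastereomeric salt, gives the 1-phenylethylammonium (1R,2R,4R)-7-oxabicyclo[2.2.1]hept-5-ene-2-carboxylate salt F5. Acidification frees (1R,2R,4R)-7-oxabicyclo[2.2.1]hept-5-ene-2-carboxylic acid F6, and Me3SiCHN2 in MeOH–toluene gives the methyl ester, returning to the route at 4.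

**Further compounds**

F1 | step 6 | methyl (3R,4S,5R)-3,4,5-trihydroxycyclohex-1-ene-1-carboxylate (methyl shikimate) | O[C@@H]1C=C(C(=O)OC)C[C@@H](O)[C@@H]1O
F2 | step 5 | methyl (3R,4R,5R)-3,4-dihydroxy-5-{[(2E)-3-methylpent-2-enoyl]oxy}cyclohex-1-ene-1-carboxylate (methyl 5-O-acylshikimate) | O[C@@H]1C=C(C(=O)OC)C[C@@H](OC(=O)/C=C(\C)CC)[C@@H]1O
F3 | step 5 | 3,4-cyclic carbonate of methyl 5-O-[(2E)-3-methylpent-2-enoyl]shikimate | O=C1O[C@@H]2C=C(C(=O)OC)C[C@@H](OC(=O)/C=C(\C)CC)[C@@H]2O1
F4 | step 1 | racemic endo-7-oxabicyclo[2.2.1]hept-5-ene-2-carboxylic acid | OC(=O)C1CC2C=CC1O2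
F5 | step 1 | 1-phenylethylammonium (1R,2R,4R)-7-oxabicyclo[2.2.1]hept-5-ene-2-carboxylate (hand of the amine not drawn) | [O-]C(=O)[C@@H]1C[C@@H]2C=C[C@H]1O2.CC([NH3+])c1ccccc1
F6 | step 1 | (1R,2R,4R)-7-oxabicyclo[2.2.1]hept-5-ene-2-carboxylic acid | OC(=O)[C@@H]1C[C@@H]2C=C[C@H]1O2
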